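The ten-membered carbocycle (C1–C10) is not closed directly: its Z-configured trisubstituted C1=C10 olefin is treated as the scar of an extruded sulfur atom. An eleven-membered thiacycle, C1–S–C10, is closed by thiolate alkylation and oxidised to the sulfone; a Ramberg–Bäcklund reaction then deletes SO2 and contracts the ring to the (1(10)Z,4E)-cyclodecadiene in one operation. The stereotetrad is bought from the chiral pool: C1–C6 of L-fucal become C6–C10 and the C14 methyl, the ring oxygen marking the carbon that later carries sulfur. C7 is set by glycal dihydroxylation, C6 by chelation-controlled reduction; lactone and epoxy ester are added last.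

Key step: step 16

Remark: germacrane locants are used for all open-chain and macrocyclic compounds (ring C1–C10, lactone C11–C13 with C13 the exocyclic methylene, C14 = methyl on C10, C15 = methyl on C4); sugar locants are used for pyranoid compounds; DMB = 3,4-dimethoxybenzyl, PMB = 4-methoxybenzyl, TIPS = triisopropylsilyl; compounds 1, 4, 7 and 9 are assumed to be commercial.

Step 1
Reactants: 1 5-chloropent-1-yne
Product: 3 (E)-5-chloro-1-iodo-2-methylpent-1-ene, via alkenylalane 2 (not isolated)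
Conditions: Me3Al, Cp2ZrCl2 (cat.), (CH2Cl)2, rt; then I2, THF, −30 to 0 °C
Reagents that add atoms: trimethylaluminium C[Al](C)C; iodine II
Why: Negishi Zr-catalysed carboalumination adds methyl and aluminium syn across the alkyne with aluminium on the terminal carbon, and iodinolysis goes with retention, so only the E-iodide (future C4=C5, C15) should form; the alkyl chloride is inert in this chlorinated medium.

Step 2
Reactants: 4 (E)-2-methylbut-2-en-1-ol
Product: 5 [(2R,3R)-2,3-dimethyloxiran-2-yl]methanol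
Conditions: Ti(OiPr)4 (cat.), D-(−)-diisopropyl tartrate (cat.), t-BuOOH, 4 Å MS, CH2Cl2, −20 °C
Reagents that add atoms: tert-butyl hydroperoxide CC(C)(C)OO
Why: Sharpless asymmetric epoxidation of an E-trisubstituted allylic alcohol; the D-(−)-tartrate delivers oxygen to the face that gives the (2R,3R)-epoxy alcohol (the L-(+)-ester gives 2S,3S).

Step 3
Reactants: 5 [(2R,3R)-2,3-dimethyloxiran-2-yl]methanol
Product: 6 (2S,3R)-2,3-dimethyloxirane-2-carboxylic acid
Conditions: RuCl3 (cat.), NaIO4, CCl4/MeCN/H2O, 0 °C to rt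
Reagents that add atoms: sodium periodate [Na+].[O-]I(=O)(=O)=O; water O
Why: RuO4 oxidation (Sharpless conditions) takes the primary alcohol to the acid without opening the epoxide; both stereocentres are untouched (C2 becomes S only through the CIP priority change).

Step 4
Reactants: 7 3,4-di-O-acetyl-L-fucal
Product: 8 3,4-di-O-acetyl-2-iodo-L-fucal
Conditions: NIS, AgNO3 (cat.), MeCN, 80 °C
Reagents that add atoms: N-iodosuccinimide O=C1CCC(=O)N1I
Why: Silver-activated electrophilic iodination of the enol ether at C2 followed by re-elimination is the known route to 2-iodoglycals; the acetates survive.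

Step 5
Reactants: 8 3,4-di-O-acetyl-2-iodo-L-fucal; 9 (triisopropylsilyl)acetylene
Product: 10 3,4-di-O-acetyl-2-C-[(triisopropylsilyl)ethynyl]-L-fucal
Conditions: PdCl2(PPh3)2 (cat.), CuI (cat.), Et3N, THF, 45 °C
Reagents that add atoms: none
Why: Sonogashira coupling of the vinyl iodide installs C11/C13 as a base-stable silyl alkyne that stays latent until the lactone is built.

Step 6
Reactants: 10 3,4-di-O-acetyl-2-C-[(triisopropylsilyl)ethynyl]-L-fucal
Product: 11 2-C-[(triisopropylsilyl)ethynyl]-L-fucal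
Conditions: K2CO3 (cat.), MeOH, 0 °C to rt
Reagents that add atoms: none
Why: Base-catalysed transesterification removes both acetates; the enol ether and the TIPS-alkyne are stable to catalytic carbonate in methanol.

Step 7
Reactants: 11 2-C-[(triisopropylsilyl)ethynyl]-L-fucal
Product: 13 3-O-DMB-2-C-[(triisopropylsilyl)ethynyl]-L-fucal, via stannylene acetal 12 (not isolated)
Conditions: Bu2SnO, toluene, reflux (−H2O); then 3,4-dimethoxybenzyl chloride, Bu4NI (cat.), 70 °C
Reagents that add atoms: 3,4-dimethoxybenzyl chloride COc1ccc(CCl)cc1OC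
Why: Stannylene-acetal-mediated alkylation of the cis-3,4-diol goes to the pseudo-equatorial allylic O3 (future O8), the usual regiochemistry for galacto-configured cis-diols.

Step 8
Reactants: 13 3-O-DMB-2-C-[(triisopropylsilyl)ethynyl]-L-fucal
Product: 14 3-O-DMB-4-O-PMB-2-C-[(triisopropylsilyl)ethynyl]-L-fucal
Conditions: NaH, 4-methoxybenzyl chloride, Bu4NI (cat.), DMF, 0 °C to rt
Reagents that add atoms: 4-methoxybenzyl chloride COc1ccc(CCl)cc1
Why: Williamson etherification of the remaining O4 (future O9); PMB is chosen because the DMB ether can later be cleaved in its presence, and no silyl ether is present that could migrate.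

Step 9
Reactants: 14 3-O-DMB-4-O-PMB-2-C-[(triisopropylsilyl)ethynyl]-L-fucal
Product: 15 3-O-DMB-4-O-PMB-2-C-[(triisopropylsilyl)ethynyl]-L-fucopyranose (anomers)
Conditions: OsO4 (cat.), NMO, acetone/H2O, rt
Reagents that add atoms: N-methylmorpholine N-oxide C[N+]1([O-])CCOCC1; water O
Why: Upjohn dihydroxylation of the electron-rich enol ether occurs on the face opposite the C3, C4 and C5 substituents, so the new tertiary C2 hydroxyl is trans to O3 (L-fuco configuration, i.e. C7 of the target); the alkyne is far less reactive.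

Step 10
Reactants: 15 3-O-DMB-4-O-PMB-2-C-[(triisopropylsilyl)ethynyl]-L-fucopyranose; 3 (E)-5-chloro-1-iodo-2-methylpent-1-ene
Product: 17 open-chain C1–C10 triol (C6 epimers), via vinyllithium 16 (not isolated)
Conditions: 3, t-BuLi (2 equiv per 3), Et2O, −78 °C; 15, LiHMDS (2 equiv), THF, −78 °C; combine, −78 to 0 °C; aq. NH4Cl
Reagents that add atoms: none
Why: Iodine–lithium exchange with retention gives the E-vinyllithium, which adds to the open-chain aldehyde tautomer of the lactol dialkoxide to form the C5–C6 bond; the C6 epimer ratio does not matter because C6 is reset in steps 11 and 13.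

Step 11
Reactants: 17 open-chain C1–C10 triol (C6 epimers)
Product: 18 α-hydroxy enone (C6 ketone, free C10 hydroxyl)
Conditions: MnO2, CH2Cl2, rt
Reagents that add atoms: none
Why: Manganese dioxide oxidises only the allylic C6 carbinol, leaving the saturated C10 and tertiary C7 hydroxyls, so C10–OH becomes the only secondary hydroxyl in the molecule.

Step 12
Reactants: 18 α-hydroxy enone
Product: 19 C10 thioacetate enone
Conditions: PPh3, DIAD, AcSH, THF, 0 °C to rt
Reagents that add atoms: thioacetic acid CC(=O)S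
Why: Mitsunobu thioesterification at the only secondary hydroxyl (through the open-chain hydroxy enone tautomer) puts sulfur on C10 with inversion, which is irrelevant because C10 becomes sp2; the tertiary alcohol, the primary chloride and the β,β-disubstituted enone should not react under these neutral conditions.

Step 13
Reactants: 19 C10 thioacetate enone
Product: 20 (6R)-allylic alcohol thioacetate
Conditions: Zn(BH4)2, Et2O, −30 °C
Reagents that add atoms: none
Why: Chelation-controlled 1,2-reduction of an α-hydroxy ketone (Cram cyclic model): zinc bridges O6 and O7 and hydride enters from the side of the slim alkynyl group rather than the C8 chain, giving the anti 6,7-diol (6R); the thioester should survive at low temperature.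

Step 14
Reactants: 20 (6R)-allylic alcohol thioacetate
Product: 22 eleven-membered cyclic sulfide (S between C1 and C10), via thiol 21 (not isolated)
Conditions: Cs2CO3, NaI (cat.), degassed DMF/MeOH, 45 °C, slow addition (final 2 mM)
Reagents that add atoms: none
Why: Methanolysis releases the cesium thiolate, which closes the ring by intramolecular SN2 at the unhindered primary C1 (cesium thiolate macrocyclisation under high dilution); the soft thiolate does not eliminate, and oxygen nucleophiles cannot reach C1 through a small ring.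

Step 15
Reactants: 22 eleven-membered cyclic sulfide
Product: 23 eleven-membered cyclic sulfone
Conditions: (NH4)6Mo7O24 (cat.), 30% H2O2, EtOH, 0 °C to rt
Reagents that add atoms: hydrogen peroxide OO
Why: Molybdate-catalysed peroxide oxidation is selective for sulfur and should leave the trisubstituted olefin, the alkyne and the benzyl-type ethers untouched.

Step 16
Reactants: 23 eleven-membered cyclic sulfone
Product: 26 ten-membered (1(10)Z,4E)-diene diol, via α-bromo sulfone 24 (not isolated), via episulfone 25 (not isolated)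
Conditions: KOH/Al2O3, BrCF2CF2Br, t-BuOH/CH2Cl2, 0 °C to rt
Reagents that add atoms: none
Why: Ramberg–Bäcklund reaction with in situ halogenation: the sulfone is deprotonated at the C1 methylene and brominated to 24, deprotonation at C10 and 1,3-displacement of bromide (3-exo-tet) close the thiirane 1,1-dioxide 25, and cheletropic loss of SO2 bonds C1 to C10 directly, contracting the eleven-membered thiacycle to the ten-membered carbocycle. The closest precedent is the Ramberg–Bäcklund ring contraction of medium-ring cyclic sulfones to cycloalkenes. No stereocentre is created (C10 is destroyed); the new element is the C1=C10 geometry, fixed at the episulfone stage because SO2 loss is stereospecific, and the cis-fused bicyclo[8.1.0] episulfone that leads to the Z olefin should be favoured over the trans-fused one by ring strain and by equilibration of the α-bromo sulfone epimers under hydroxide. The step needs bromination and 1,3-elimination to outrun E1cB loss of the C9 PMB ether from the C10 carbanion; initial bromination at the less hindered C1 and the fast three-membered closure are expected to secure this. The dibromotetrafluoroethane leaves as tetrafluoroethylene and not as a carbene, so the trisubstituted olefins are safe; the C6/C7 hydroxyls are carried as alkoxides and the TIPS group keeps the alkyne from being halogenated.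

Step 17
Reactants: 26 ten-membered (1(10)Z,4E)-diene diol
Product: 27 terminal alkyne diol
Conditions: TBAF, THF, 0 °C
Reagents that add atoms: none
Why: Fluoride cleaves the alkynyl C–Si bond; there are no silyl ethers or esters in the molecule to interfere.

Step 18
Reactants: 27 terminal alkyne diol
Product: 28 8-O-DMB-9-O-PMB α-methylene-γ-lactone (12,6-olide)
Conditions: PdCl2 (cat.), SnCl2 (cat.), PPh3 (cat.), CO (7 atm), MeCN, 70 °C
Reagents that add atoms: carbon monoxide [C-]#[O+]
Why: Norton-type Pd-catalysed cyclocarbonylation of a 2-ethynyl alkanol: the only free secondary hydroxyl (C6) forms the alkoxycarbonyl–Pd species, which adds across the alkyne in 5-exo-dig mode to give the trans-fused α-methylene lactone, trans fusion being preset by C6 and C7 and precedented for trans-2-ethynylcycloalkanols.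

Step 19
Reactants: 28 8-O-DMB-9-O-PMB α-methylene-γ-lactone
Product: 29 C8 alcohol (9-O-PMB lactone)
Conditions: DDQ (1.1 equiv), CH2Cl2/pH 7 buffer, 0 °C
Reagents that add atoms: none
Why: DDQ oxidises the more electron-rich 3,4-dimethoxybenzyl ether much faster than the PMB ether, so only C8–OH is freed; the aqueous buffer hydrolyses the oxocarbenium ion and prevents acetal formation with O7.

Step 20
Reactants: 29 C8 alcohol (9-O-PMB lactone); 6 (2S,3R)-2,3-dimethyloxirane-2-carboxylic acid
Product: 31 C8 epoxy ester (9-O-PMB), via mixed anhydride 30 (not isolated)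
Conditions: 6, 2,4,6-trichlorobenzoyl chloride, Et3N, THF, rt; then 29, DMAP, toluene, rt to 40 °C
Reagents that add atoms: none
Why: Yamaguchi esterification acylates the only secondary hydroxyl (the tertiary C7–OH is inert), and the acid cannot epimerise because its α-carbon is quaternary.

Step 21
Reactants: 31 C8 epoxy ester (9-O-PMB)
Product: 32 CNP0420662.1 (target)
Conditions: DDQ (excess), CH2Cl2/pH 7 buffer, rt
Reagents that add atoms: none
Why: Oxidative removal of the allylic PMB ether under buffered neutral conditions, which the epoxy ester, the α-methylene lactone and the cyclodecadiene should tolerate.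

Compound list
1 | 5-chloropent-1-yne | C#CCCCCl | starting material
2 | (E)-(5-chloro-2-methylpent-1-en-1-yl)dimethylalane | ClCCC/C(C)=C/[Al](C)C | intermediate (not isolated)
3 | (E)-5-chloro-1-iodo-2-methylpent-1-ene (C1–C5, C15) | ClCCC/C(C)=C/I | intermediate
4 | (E)-2-methylbut-2-en-1-ol (tiglyl alcohol) | C/C=C(\C)CO | starting material
5 | [(2R,3R)-2,3-dimethyloxiran-2-yl]methanol | OC[C@@]1(C)O[C@@H]1C | intermediate
6 | (2S,3R)-2,3-dimethyloxirane-2-carboxylic acid | OC(=O)[C@@]1(C)O[C@@H]1C | intermediate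
7 | 3,4-di-O-acetyl-L-fucal [(2S,3R,4S)-2-methyl-3,4-dihydro-2H-pyran-3,4-diyl diacetate] | C1=C[C@H](OC(C)=O)[C@H](OC(C)=O)[C@H](C)O1 | starting material
8 | 3,4-di-O-acetyl-2-iodo-L-fucal | C1=C(I)[C@H](OC(C)=O)[C@H](OC(C)=O)[C@H](C)O1 | intermediate
9 | (triisopropylsilyl)acetylene | C#C[Si](C(C)C)(C(C)C)C(C)C | starting material
10 | 3,4-di-O-acetyl-2-C-[(triisopropylsilyl)ethynyl]-L-fucal | C1=C(C#C[Si](C(C)C)(C(C)C)C(C)C)[C@H](OC(C)=O)[C@H](OC(C)=O)[C@H](C)O1 | intermediate
11 | 2-C-[(triisopropylsilyl)ethynyl]-L-fucal (3,4-diol) | C1=C(C#C[Si](C(C)C)(C(C)C)C(C)C)[C@H](O)[C@H](O)[C@H](C)O1 | intermediate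
12 | 3,4-O-dibutylstannylene acetal of 11 | C1=C(C#C[Si](C(C)C)(C(C)C)C(C)C)[C@@H]2O[Sn](CCCC)(CCCC)O[C@@H]2[C@H](C)O1 | intermediate (not isolated)
13 | 3-O-(3,4-dimethoxybenzyl)-2-C-[(triisopropylsilyl)ethynyl]-L-fucal | C1=C(C#C[Si](C(C)C)(C(C)C)C(C)C)[C@H](OCc2ccc(OC)c(OC)c2)[C@H](O)[C@H](C)O1 | intermediate
14 | 3-O-(3,4-dimethoxybenzyl)-4-O-(4-methoxybenzyl)-2-C-[(triisopropylsilyl)ethynyl]-L-fucal | C1=C(C#C[Si](C(C)C)(C(C)C)C(C)C)[C@H](OCc2ccc(OC)c(OC)c2)[C@H](OCc2ccc(OC)cc2)[C@H](C)O1 | intermediate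
15 | 3-O-(3,4-dimethoxybenzyl)-4-O-(4-methoxybenzyl)-2-C-[(triisopropylsilyl)ethynyl]-L-fucopyranose (anomers) | OC1[C@](O)(C#C[Si](C(C)C)(C(C)C)C(C)C)[C@H](OCc2ccc(OC)c(OC)c2)[C@H](OCc2ccc(OC)cc2)[C@H](C)O1 | intermediate
16 | (E)-(5-chloro-2-methylpent-1-en-1-yl)lithium | ClCCC/C(C)=C/[Li] | intermediate (not isolated)
17 | (4E,7R,8R,9R,10S)-1-chloro-8-(3,4-dimethoxybenzyloxy)-9-(4-methoxybenzyloxy)-4-methyl-7-[(triisopropylsilyl)ethynyl]undec-4-ene-6,7,10-triol (C6 epimers) | ClCCC/C(C)=C/C(O)[C@](O)(C#C[Si](C(C)C)(C(C)C)C(C)C)[C@H](OCc1ccc(OC)c(OC)c1)[C@H](OCc1ccc(OC)cc1)[C@@H](O)C | intermediate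
18 | (4E,7S,8R,9R,10S)-1-chloro-7,10-dihydroxy-8-(3,4-dimethoxybenzyloxy)-9-(4-methoxybenzyloxy)-4-methyl-7-[(triisopropylsilyl)ethynyl]undec-4-en-6-one | ClCCC/C(C)=C/C(=O)[C@](O)(C#C[Si](C(C)C)(C(C)C)C(C)C)[C@H](OCc1ccc(OC)c(OC)c1)[C@H](OCc1ccc(OC)cc1)[C@@H](O)C | intermediate
19 | (4E,7S,8R,9S,10R)-10-(acetylsulfanyl)-1-chloro-7-hydroxy-8-(3,4-dimethoxybenzyloxy)-9-(4-methoxybenzyloxy)-4-methyl-7-[(triisopropylsilyl)ethynyl]undec-4-en-6-one | ClCCC/C(C)=C/C(=O)[C@](O)(C#C[Si](C(C)C)(C(C)C)C(C)C)[C@H](OCc1ccc(OC)c(OC)c1)[C@H](OCc1ccc(OC)cc1)[C@H](SC(C)=O)C | intermediate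
20 | (4E,6R,7R,8R,9S,10R)-10-(acetylsulfanyl)-1-chloro-8-(3,4-dimethoxybenzyloxy)-9-(4-methoxybenzyloxy)-4-methyl-7-[(triisopropylsilyl)ethynyl]undec-4-ene-6,7-diol | ClCCC/C(C)=C/[C@@H](O)[C@](O)(C#C[Si](C(C)C)(C(C)C)C(C)C)[C@H](OCc1ccc(OC)c(OC)c1)[C@H](OCc1ccc(OC)cc1)[C@H](SC(C)=O)C | intermediate
21 | 10-sulfanyl analogue of 20 (free thiol) | ClCCC/C(C)=C/[C@@H](O)[C@](O)(C#C[Si](C(C)C)(C(C)C)C(C)C)[C@H](OCc1ccc(OC)c(OC)c1)[C@H](OCc1ccc(OC)cc1)[C@H](S)C | intermediate (not isolated)
22 | eleven-membered cyclic sulfide, S between C1 and C10; (4E,6R,7R,8R,9S,10R)-6,7-diol, 7-(TIPS-ethynyl), 8-O-DMB, 9-O-PMB | C1CC/C(C)=C/[C@@H](O)[C@](O)(C#C[Si](C(C)C)(C(C)C)C(C)C)[C@H](OCc2ccc(OC)c(OC)c2)[C@H](OCc2ccc(OC)cc2)[C@@H](C)S1 | intermediate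
23 | S,S-dioxide of 22 (eleven-membered cyclic sulfone) | C1CC/C(C)=C/[C@@H](O)[C@](O)(C#C[Si](C(C)C)(C(C)C)C(C)C)[C@H](OCc2ccc(OC)c(OC)c2)[C@H](OCc2ccc(OC)cc2)[C@@H](C)S1(=O)=O | intermediate
24 | 1-bromo derivative of 23 (C1 epimers) | BrC1CC/C(C)=C/[C@@H](O)[C@](O)(C#C[Si](C(C)C)(C(C)C)C(C)C)[C@H](OCc2ccc(OC)c(OC)c2)[C@H](OCc2ccc(OC)cc2)[C@@H](C)S1(=O)=O | intermediate (not isolated)
25 | C1–C10 episulfone (thiirane 1,1-dioxide fused to the ten-membered ring) | C12CC/C(C)=C/[C@@H](O)[C@](O)(C#C[Si](C(C)C)(C(C)C)C(C)C)[C@H](OCc3ccc(OC)c(OC)c3)[C@H](OCc3ccc(OC)cc3)C1(C)S2(=O)=O | intermediate (not isolated)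
26 | (1(10)Z,4E,6R,7R,8R,9R)-8-(3,4-dimethoxybenzyloxy)-9-(4-methoxybenzyloxy)-4,10-dimethyl-7-[(triisopropylsilyl)ethynyl]cyclodeca-1(10),4-diene-6,7-diol | C1/C(C)=C/[C@@H](O)[C@](O)(C#C[Si](C(C)C)(C(C)C)C(C)C)[C@H](OCc2ccc(OC)c(OC)c2)[C@H](OCc2ccc(OC)cc2)/C(C)=C\C1 | intermediate
27 | 7-ethynyl analogue of 26 (terminal alkyne) | C1/C(C)=C/[C@@H](O)[C@](O)(C#C)[C@H](OCc2ccc(OC)c(OC)c2)[C@H](OCc2ccc(OC)cc2)/C(C)=C\C1 | intermediate
28 | (1(10)Z,4E,6R,7R,8R,9R)-8-(3,4-dimethoxybenzyloxy)-7-hydroxy-9-(4-methoxybenzyloxy)germacra-1(10),4,11(13)-trien-12,6-olide | C=C1C(=O)O[C@@H]2/C=C(\C)CC/C=C(/C)[C@@H](OCc3ccc(OC)cc3)[C@@H](OCc3ccc(OC)c(OC)c3)[C@@]12O | intermediate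
29 | (1(10)Z,4E,6R,7S,8R,9R)-7,8-dihydroxy-9-(4-methoxybenzyloxy)germacra-1(10),4,11(13)-trien-12,6-olide | C=C1C(=O)O[C@@H]2/C=C(\C)CC/C=C(/C)[C@@H](OCc3ccc(OC)cc3)[C@@H](O)[C@@]12O | intermediate
30 | mixed anhydride of 6 with 2,4,6-trichlorobenzoic acid | O=C(OC(=O)c1c(Cl)cc(Cl)cc1Cl)[C@@]1(C)O[C@@H]1C | intermediate (not isolated)
31 | 9-O-PMB ether of the target (8-O-[(2S,3R)-2,3-epoxy-2-methylbutanoyl]) | C=C1C(=O)O[C@@H]2/C=C(\C)CC/C=C(/C)[C@@H](OCc3ccc(OC)cc3)[C@@H](OC(=O)[C@@]3(C)O[C@@H]3C)[C@@]12O | intermediate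
32 | CNP0420662.1, (1(10)Z,4E,6R,7R,8R,9R)-7,9-dihydroxy-8-[(2S,3R)-2,3-epoxy-2-methylbutanoyloxy]germacra-1(10),4,11(13)-trien-12,6-olide | C=C1C(=O)O[C@@H]2/C=C(\C)CC/C=C(/C)[C@@H](O)[C@@H](OC(=O)[C@@]3(C)O[C@@H]3C)[C@@]12O | target

Total step count: 21 steps. Longest linear sequence: 18 steps (steps 4–21, from 3,4-di-O-acetyl-L-fucal 7).

Steps most likely to fail

1. Step 16 (Ramberg–Bäcklund ring contraction). The C10 carbanion may expel the C9 benzyloxy group (E1cB) before bromide is displaced, or the episulfone may close or epimerise to the trans-fused isomer and erode the Z selectivity. Fallback (sets out from 18, returns at 26): chelation-controlled Zn(BH4)2 reduction of 18 would give the (6R)-triol F1; 2,2-dimethoxypropane/PPTS would tie O6 and O7 into the acetonide F2; Dess–Martin oxidation of the remaining C10 carbinol would give the methyl ketone F3; PPh3 with catalytic NaI in refluxing MeCN would turn the primary chloride into the phosphonium chloride F4; KHMDS under high dilution would close the ten-membered ring directly by intramolecular Wittig olefination, which is Z-selective for unstabilised ylides with α-alkoxy ketones, to the ring-closed acetonide F5; aqueous acetic acid would then release 26.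

2. Step 14 (eleven-membered ring closure by thiolate alkylation). Intermolecular alkylation and disulfide formation may outrun the entropically costly ring closure. Fallback (sets out from 18, returns at 22): MsCl/Et3N would mesylate the lone secondary hydroxyl of 18 to give the enone mesylate F6; Zn(BH4)2 reduction would give the (6R)-alcohol mesylate F7; Na2S·9H2O in DMF/EtOH under high dilution would then introduce sulfur in the ring-closing event itself by double displacement (primary chloride first, then the secondary mesylate with inversion), giving 22 with the same C10 configuration.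

3. Step 18 (Pd-catalysed cyclocarbonylation). The electrophilic Pd(II) catalyst at 70 °C may trigger Cope or transannular reactions of the 1,5-diene or ionise the tertiary propargylic alcohol instead of carbonylating through O6. Fallback (sets out from 27, returns at 28): Mo(CO)3(CNt-Bu)3-catalysed hydrostannation with Bu3SnH would place tin on the internal alkyne carbon to give the α-stannyl alkene F8; iododestannylation with I2 at 0 °C would give the 2-iodoalkene F9; Pd(PPh3)4, CO (1 atm) and K2CO3 in THF at 40 °C would then close the lactone by carbonylative lactonisation of the vinyl iodide with the C6 hydroxyl to give 28.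

Further compounds
F1 | step 16 | (6R)-triol, single C6 epimer of 17 | ClCCC/C(C)=C/[C@@H](O)[C@](O)(C#C[Si](C(C)C)(C(C)C)C(C)C)[C@H](OCc1ccc(OC)c(OC)c1)[C@H](OCc1ccc(OC)cc1)[C@@H](O)C
F2 | step 16 | 6,7-O-isopropylidene acetal of F1 (free C10 hydroxyl) | ClCCC/C(C)=C/[C@H]1OC(C)(C)O[C@@]1(C#C[Si](C(C)C)(C(C)C)C(C)C)[C@H](OCc1ccc(OC)c(OC)c1)[C@H](OCc1ccc(OC)cc1)[C@@H](O)C
F3 | step 16 | C10 methyl ketone from F2 | ClCCC/C(C)=C/[C@H]1OC(C)(C)O[C@@]1(C#C[Si](C(C)C)(C(C)C)C(C)C)[C@H](OCc1ccc(OC)c(OC)c1)[C@H](OCc1ccc(OC)cc1)C(C)=O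
F4 | step 16 | C1 triphenylphosphonium chloride of F3 | [Cl-].C(CC[P+](c1ccccc1)(c1ccccc1)c1ccccc1)/C(C)=C/[C@H]1OC(C)(C)O[C@@]1(C#C[Si](C(C)C)(C(C)C)C(C)C)[C@H](OCc1ccc(OC)c(OC)c1)[C@H](OCc1ccc(OC)cc1)C(C)=O
F5 | step 16 | 6,7-O-isopropylidene acetal of 26 | C1/C(C)=C/[C@H]2OC(C)(C)O[C@@]2(C#C[Si](C(C)C)(C(C)C)C(C)C)[C@H](OCc3ccc(OC)c(OC)c3)[C@H](OCc3ccc(OC)cc3)/C(C)=C\C1
F6 | step 14 | C10 methanesulfonate of 18 | ClCCC/C(C)=C/C(=O)[C@](O)(C#C[Si](C(C)C)(C(C)C)C(C)C)[C@H](OCc1ccc(OC)c(OC)c1)[C@H](OCc1ccc(OC)cc1)[C@@H](OS(C)(=O)=O)C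
F7 | step 14 | (6R)-alcohol from F6 (C10 methanesulfonate, C1 chloride) | ClCCC/C(C)=C/[C@@H](O)[C@](O)(C#C[Si](C(C)C)(C(C)C)C(C)C)[C@H](OCc1ccc(OC)c(OC)c1)[C@H](OCc1ccc(OC)cc1)[C@@H](OS(C)(=O)=O)C
F8 | step 18 | 7-[1-(tributylstannyl)vinyl] analogue of 27 | C1/C(C)=C/[C@@H](O)[C@](O)(C(=C)[Sn](CCCC)(CCCC)CCCC)[C@H](OCc2ccc(OC)c(OC)c2)[C@H](OCc2ccc(OC)cc2)/C(C)=C\C1
F9 | step 18 | 7-(1-iodovinyl) analogue of 27 | C1/C(C)=C/[C@@H](O)[C@](O)(C(I)=C)[C@H](OCc2ccc(OC)c(OC)c2)[C@H](OCc2ccc(OC)cc2)/C(C)=C\C1
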